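## The problem

The target 20 is a 2-arylbenzofuran. Its core (benzo ring A fused to furan ring B) carries a 3,5-dihydroxyphenyl group (ring C) at C2, a free hydroxyl at C6 and a geranyl chain at C7, the ring A carbon wedged between C7a–O1 and the C6 oxygen. There is no stereocentre. The only stereochemical element is the (E) double bond C2′=C3′ of the chain, which is best bought with geranyl bromide and then kept away from anything that could protonate, ionise or deprotonate next to it. Two tasks follow: the chain must go onto the one arene carbon flanked by two oxygens and nowhere else, and ring C must be joined to C2 of the furan. The fragile parts are the two trisubstituted alkenes and the three electron-rich phenols. The alkenes rule out hydrogenolysis and strong Brønsted or Lewis acid, because a free C6 hydroxyl adds to C3′ to give a chroman and the 1,5-diene can undergo cation–olefin cyclisation. The phenols, on an electron-rich benzofuran, oxidise easily as phenoxides in air. The feature that opens the key step is ring C: C1″ is bonded to C2 of the benzofuran, C3″ and C5″ carry hydroxyls, and C2″, C4″ and C6″ carry hydrogen, the alternating pattern of an acetate-derived resorcinol. With a carboxyl imagined on C6″, ring C is a 6-substituted 2,4-dihydroxybenzoate, the aldol-folding product of a linear 3,5,7-triketo ester whose C7 ketone is a benzofuran-2-yl ketone. Ring C can therefore be grown from a benzofuran-2-carboxylate.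

## Retrosynthesis

**20 to 19.** The last bond cut is the O–allyl bond at C6. The C6 oxygen must stay capped from the furan annulation to the ring C closure: as a phenoxide it is in through-conjugation with the C2 acyl group (via C3a and C3) and would deaden both the ester of 12 and the ketone of 15. An allyl ether is preferred to a methoxymethyl ether, whose removal would expose the finished ortho-geranyl phenol to acid, and to a benzyl ether, which cannot be removed beside the chain alkenes. The forward step asks only that zerovalent palladium ionise an aryl allyl ether and pass the allyl group to an amine.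

**19 to 17 (through acid 18).** A carboxyl is added retrosynthetically at C6″, ortho to the benzofuranyl group and to the C5″ hydroxyl. This makes ring C a β-resorcylate and so a polyketide folding product. The forward reaction is ester hydrolysis and loss of CO2 from the 2,4-dihydroxybenzoic acid 18, which is easy because the ring protonates at the carboxyl-bearing carbon.

**17 to 15 (through carbinol 16).** The C1″–C6″ bond is cut and ring C is unfolded to the triketo ester 15. The neighbouring options were to cross-couple an intact resorcinol unit to C2 or to form one of the rings of the benzofuran late (see below). This cut instead takes ring C back to a six-carbon acyclic chain and asks of the benzofuran only that it be an ester. The forward reaction must close by aldol addition (C2 of the chain onto the C7 ketone) and not by Claisen condensation or lactonisation.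

**15 to 12 and 13 (through trianion 14).** The bond between the benzofuranyl carbonyl carbon (C7) and C6 of the chain is cut. This Claisen-type acylation splits 15 into two pieces of similar size, and all six chain carbons come in one purchased reagent, 13. Building the chain by two successive two-carbon extensions would cost more steps. The forward reaction needs the terminal carbanion of 14 to attack a non-enolisable heteroaryl ester.

**12 to 9 and 10 (through ether 11).** Ring B is cut at O1–C2 and C2=C3. The salicylaldehyde 9 and methyl bromoacetate 10 deliver the furan with the ester already at C2 in one operation (Rap–Stoermer-type annulation). Cutting C7a–O1 or C3–C3a would need a pre-functionalised arene with no simpler source.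

**9 to 8 to 7.** The C4 oxygen of the aldehyde (later C6–O) is differentiated from the C2 oxygen (later O1) by hydrogen bonding: in diol 8 the 2-hydroxyl is chelated to the formyl group, so only the 4-hydroxyl is allylated. Diol 8 comes from the bis(methoxymethyl) ether 7, whose two acetals were needed only as directing groups.

**7 to 5 (through aryllithium 6), 5 to 2 and 3 (through aryllithium 4), 2 to 1.** The formyl carbon and the geranyl chain are both introduced by directed ortho-metalation. Lithiation of 2 occurs only at the carbon between the two acetal oxygens, which puts the chain exactly where the target has it. Direct C-geranylation of resorcinol or of 2,4-dihydroxybenzaldehyde would favour the other ortho position or give mixtures. A second lithiation of 5, ortho to one acetal, followed by DMF gives 7. Resorcinol 1 and geranyl bromide 3 are the starting materials.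

## Roads not taken

**Alternative 1:** The cut is the C2=C3 double bond of the furan. The precursor is the aryl ester A2, in which the phenolic oxygen of a 3-geranyl salicylaldehyde carries a bis-silylated 3,5-dihydroxybenzoyl group. Low-valent titanium from TiCl3 and zinc dust in refluxing dimethoxyethane would couple the formyl carbon with the ester carbonyl carbon (McMurry-type coupling) to give A1, and fluoride would then free the phenols.
- Merits: convergent; ring C is bought intact; the aldehyde is a close relative of 9. The road is about three steps shorter and needs neither polyanion chemistry nor a decarboxylation.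
- Weak points: attack on the poorly electrophilic ester carbonyl must beat intermolecular pinacol coupling of the aldehyde. A2 is an activated phenyl ester prone to acyl transfer. The medium (Lewis-acidic titanium and zinc chlorides, about 85 °C, long reaction time) is the kind that cyclises a geranyl chain and loosens aryl silyl ethers, after which a free C6 phenol sits next to the chain under acid.
- Comparison: on step count and convergence Alternative 1 is better. The chosen plan sets against it that, once the chain is attached, only one step is acidic, and that its ring closure is of an established type. It pays with a longer linear sequence.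

**Alternative 2:** The cuts are C2–C3 and C3a–C7a, so that furan and ring A form together. Heating the oxazole keto-alkyne A4 in o-dichlorobenzene would add the tethered alkyne across C2 and C5 of the oxazole (Kondrat'eva-type cycloaddition) and expel the N3–C4 unit as a nitrile. The product is the dihydrobenzofuranone A3 as a diastereomer mixture. Elimination of silanol, enolisation to the C6 phenol and removal of the silyl ethers would follow.
- Merits: two rings and two C–C bonds form in one reagent-free step; the positions of the C7 chain and the C6 oxygen are fixed by the tether; ring C is bought. This key step builds more than the chosen one, which forms one bond and one ring.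
- Weak points: A4 is a demanding target in itself. The carbon that carries the chain is α to a ketone and attached to the oxazole, so it is easily enolised, and the ketone also bears a β-silyloxy propargyl unit that can eliminate. The cycloaddition needs about 180 °C, and three operations remain after it.
- Comparison: the chosen plan has the less powerful key step but reaches its precursor 15 in seven ordinary steps from 1.

**Alternative 3:** The cut is C4–C5 of ring A. In the furan A6, a formyl group at furan C3 and a 1-geranyl-2-oxopropyl side chain at furan C2 would be joined by DBU: aldol condensation of the methyl ketone with the aldehyde, then tautomerisation of the dienone to the phenol A5. One fluoride step would then give 20.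
- Merits: mild base; the C6 hydroxyl appears free with the chain already in place; the end game is a single neutral desilylation. That is better than the two steps, one in hot alkali, that follow the chosen key step.
- Weak points: the difficulty moves into A6, a 2,3,5-trisubstituted furan with an α-branched, doubly activated ketone. Its assembly (regioselective furan substitution, α-geranylation with C- versus O-alkylation and dialkylation) has no short precedent and would probably cost more than the steps saved. The aldehyde and the enolisable ketone can also condense between molecules.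
- Comparison: after the key step Alternative 3 is superior. The chosen plan sets against it a precursor made by standard operations from cheap materials.

Key step: step 8

Assumption: geranyl means the (2E)-3,7-dimethylocta-2,6-dien-1-yl group throughout, and methyl 3,5-dioxohexanoate (13) is taken as a purchased compound.

## Route

Step 1
Reactants: 1 resorcinol
Product: 2 1,3-bis(methoxymethoxy)benzene
Conditions: NaH, MOMCl, DMF, 0 °C → rt
Reagents that add atoms: chloromethyl methyl ether, COCCl
Why: Williamson-type O-alkylation of both phenoxides; the two acetal ethers are the directing groups for the next two steps.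

Step 2
Reactants: 2 1,3-bis(methoxymethoxy)benzene; 3 geranyl bromide
Product: 5 2-geranyl-1,3-bis(methoxymethoxy)benzene, via 2-lithio-1,3-bis(methoxymethoxy)benzene 4 (not isolated)
Conditions: n-BuLi, THF, 0 °C → rt; then CuI (10 mol %), 3, −78 °C → rt
Reagents that add atoms: none
Why: Directed ortho-metalation takes place only at the carbon flanked by both acetal oxygens; the aryllithium is alkylated at the primary carbon of the allylic bromide, with CuI suppressing allylic transposition, so the (E) alkene is carried over unchanged.

Step 3
Reactants: 5 2-geranyl-1,3-bis(methoxymethoxy)benzene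
Product: 7 3-geranyl-2,4-bis(methoxymethoxy)benzaldehyde, via aryllithium 6 (not isolated)
Conditions: n-BuLi, TMEDA, THF, −20 → 0 °C; DMF, −78 °C → rt; H2O
Reagents that add atoms: N,N-dimethylformamide, CN(C)C=O
Why: Second directed ortho-metalation, now at the ring position ortho to one acetal ether (the two such positions are equivalent), followed by formylation with DMF (Bouveault-type); coordination of lithium by the acetal should favour ring over side-chain deprotonation.

Step 4
Reactants: 7 3-geranyl-2,4-bis(methoxymethoxy)benzaldehyde
Product: 8 3-geranyl-2,4-dihydroxybenzaldehyde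
Conditions: aq. HCl (2 M), MeOH, rt
Reagents that add atoms: none
Why: Acid-catalysed acetal solvolysis; oxocarbenium formation from the acetals is far faster than protonation of a trisubstituted alkene in dilute acid at room temperature, and the phenols are deactivated by the formyl group, so the chain should survive.

Step 5
Reactants: 8 3-geranyl-2,4-dihydroxybenzaldehyde
Product: 9 4-(allyloxy)-3-geranyl-2-hydroxybenzaldehyde
Conditions: allyl bromide (1.05 equiv), K2CO3 (1.1 equiv), acetone, rt → 45 °C
Reagents that add atoms: allyl bromide, C=CCBr
Why: Regioselective Williamson etherification; the 2-hydroxyl is held in a hydrogen bond to the formyl group and is the less acidic and less nucleophilic one, so the para-hydroxyl is alkylated.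

Step 6
Reactants: 9 4-(allyloxy)-3-geranyl-2-hydroxybenzaldehyde; 10 methyl bromoacetate
Product: 12 methyl 6-(allyloxy)-7-geranylbenzofuran-2-carboxylate, via aryloxyacetate 11 (not isolated)
Conditions: 10, K2CO3, DMF, 4 Å MS, 90 °C
Reagents that add atoms: none
Why: Rap–Stoermer-type benzofuran annulation: O-alkylation of the phenoxide, then intramolecular aldol condensation of the ester α-carbon with the ortho formyl group and dehydration to the aromatic furan; the allyl ether is far below its Claisen rearrangement temperature.

Step 7
Reactants: 12 methyl 6-(allyloxy)-7-geranylbenzofuran-2-carboxylate; 13 methyl 3,5-dioxohexanoate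
Product: 15 methyl 7-[6-(allyloxy)-7-geranylbenzofuran-2-yl]-3,5,7-trioxoheptanoate, via trilithium trianion 14 (not isolated)
Conditions: 13 (2.2 equiv), LiN(i-Pr)2 (6.6 equiv), THF, −78 → 0 °C; then 12, 0 °C → rt; AcOH
Reagents that add atoms: none
Why: Claisen-type C-acylation of a β,δ-diketo ester trianion, which reacts at its last-formed, most basic terminal carbon with a non-enolisable ester; the trianion is used in excess because the product gives up a proton to it, and exactly three equivalents of amide per 13 leave no free amide to isomerise the allyl ether.

Step 8
Reactants: 15 methyl 7-[6-(allyloxy)-7-geranylbenzofuran-2-yl]-3,5,7-trioxoheptanoate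
Product: 17 methyl 2-[6-(allyloxy)-7-geranylbenzofuran-2-yl]-4,6-dihydroxybenzoate, via cyclic aldol adduct 16 (not isolated)
Conditions: aq. KOH (1 M), THF, rt, Ar; then AcOH to pH 5
Reagents that add atoms: none
Why: This is the aldol cyclisation–aromatisation of a 7-aryl-3,5,7-triketo ester in aqueous hydroxide, a known biomimetic route to 6-substituted 2,4-dihydroxybenzoates, applied here to a benzofuran-2-yl ketone. In KOH the chain is held as a polyenolate, which protects it from retro-Claisen cleavage, and the carbon between the C3 ketone and the ester (C2) adds to the C7 ketone, forming the C1″–C6″ bond and the carbinol 16. Ring C closes in a six-membered exo-trig mode (enolate endocyclic with respect to the C3 ketone), which is a favoured closure. Loss of water from 16 and enolisation of the C3 and C5 carbonyls give the aromatic ring and make the closure irreversible. The two stereocentres of 16 are transient and disappear on aromatisation, so no stereocontrol is needed. The selectivity required is aldol closure over Claisen closure (C6 onto the ester carbonyl, which would give an acylphloroglucinol) and over lactonisation of the C5 enolate oxygen to a 4-hydroxypyranone. The medium should secure it, since water without magnesium or alkoxide leaves the ester unactivated by chelation and lets any tetrahedral adduct revert. The substrate helps as well: its C7 ketone sits on the electron-poor C2 of the benzofuran, and the allyl cap on the C6 oxygen prevents a phenoxide from feeding electron density into that carbonyl.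

Step 9
Reactants: 17 methyl 2-[6-(allyloxy)-7-geranylbenzofuran-2-yl]-4,6-dihydroxybenzoate
Product: 19 5-[6-(allyloxy)-7-geranylbenzofuran-2-yl]benzene-1,3-diol, via resorcylic acid 18 (not isolated)
Conditions: KOH, H2O–MeOH, reflux, Ar; then AcOH to pH 5, 60 °C
Reagents that add atoms: none
Why: Saponification followed by protodecarboxylation of a 2,4-dihydroxybenzoic acid, which loses CO2 readily through ipso protonation of the electron-rich ring; the allyl ether and the chain are inert to aqueous alkali and to acetic acid, and the C6 oxygen is still capped during acidification.

Step 10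
Reactants: 19 5-[6-(allyloxy)-7-geranylbenzofuran-2-yl]benzene-1,3-diol
Product: 20 5-(7-geranyl-6-hydroxybenzofuran-2-yl)benzene-1,3-diol (the target)
Conditions: Pd(PPh3)4 (5 mol %), morpholine, THF, rt, Ar
Reagents that add atoms: none
Why: Tsuji–Trost deallylation: zerovalent palladium ionises the aryl allyl ether and morpholine traps the π-allyl complex; the chain is attached through carbon and has no leaving group, the isolated alkenes do not react, and the conditions are neutral, so no chroman can form.

## Compound list

1 | resorcinol (benzene-1,3-diol) | Oc1cccc(O)c1 | starting material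
2 | 1,3-bis(methoxymethoxy)benzene | COCOc1cccc(OCOC)c1 | intermediate
3 | geranyl bromide, (2E)-1-bromo-3,7-dimethylocta-2,6-diene | CC(C)=CCC/C(C)=C/CBr | starting material
4 | 2-lithio-1,3-bis(methoxymethoxy)benzene (not isolated) | [Li]c1c(OCOC)cccc1OCOC | intermediate
5 | 2-geranyl-1,3-bis(methoxymethoxy)benzene, (E) | CC(C)=CCC/C(C)=C/Cc1c(OCOC)cccc1OCOC | intermediate
6 | [3-geranyl-2,4-bis(methoxymethoxy)phenyl]lithium, (E) (not isolated) | CC(C)=CCC/C(C)=C/Cc1c(OCOC)ccc([Li])c1OCOC | intermediate
7 | 3-geranyl-2,4-bis(methoxymethoxy)benzaldehyde, (E) | CC(C)=CCC/C(C)=C/Cc1c(OCOC)ccc(C=O)c1OCOC | intermediate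
8 | 3-geranyl-2,4-dihydroxybenzaldehyde, (E) | CC(C)=CCC/C(C)=C/Cc1c(O)ccc(C=O)c1O | intermediate
9 | 4-(allyloxy)-3-geranyl-2-hydroxybenzaldehyde, (E) | CC(C)=CCC/C(C)=C/Cc1c(OCC=C)ccc(C=O)c1O | intermediate
10 | methyl bromoacetate | COC(=O)CBr | starting material
11 | methyl 2-[3-(allyloxy)-6-formyl-2-geranylphenoxy]acetate, (E) (not isolated) | CC(C)=CCC/C(C)=C/Cc1c(OCC=C)ccc(C=O)c1OCC(=O)OC | intermediate
12 | methyl 6-(allyloxy)-7-geranylbenzofuran-2-carboxylate, (E) | CC(C)=CCC/C(C)=C/Cc1c(OCC=C)ccc2cc(C(=O)OC)oc12 | intermediate
13 | methyl 3,5-dioxohexanoate | COC(=O)CC(=O)CC(C)=O | starting material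
14 | trilithium trianion of methyl 3,5-dioxohexanoate (not isolated) | [Li+].[Li+].[Li+].COC(=O)[CH-]C(=O)[CH-]C(=O)[CH2-] | intermediate
15 | methyl 7-[6-(allyloxy)-7-geranylbenzofuran-2-yl]-3,5,7-trioxoheptanoate, (E) | CC(C)=CCC/C(C)=C/Cc1c(OCC=C)ccc2cc(C(=O)CC(=O)CC(=O)CC(=O)OC)oc12 | intermediate
16 | methyl 2-[6-(allyloxy)-7-geranylbenzofuran-2-yl]-2-hydroxy-4,6-dioxocyclohexane-1-carboxylate, (E) chain, transient mixture of stereoisomers at the two ring centres (not isolated) | CC(C)=CCC/C(C)=C/Cc1c(OCC=C)ccc2cc(C3(O)CC(=O)CC(=O)C3C(=O)OC)oc12 | intermediate
17 | methyl 2-[6-(allyloxy)-7-geranylbenzofuran-2-yl]-4,6-dihydroxybenzoate, (E) | CC(C)=CCC/C(C)=C/Cc1c(OCC=C)ccc2cc(-c3cc(O)cc(O)c3C(=O)OC)oc12 | intermediate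
18 | 2-[6-(allyloxy)-7-geranylbenzofuran-2-yl]-4,6-dihydroxybenzoic acid, (E) (not isolated) | CC(C)=CCC/C(C)=C/Cc1c(OCC=C)ccc2cc(-c3cc(O)cc(O)c3C(=O)O)oc12 | intermediate
19 | 5-[6-(allyloxy)-7-geranylbenzofuran-2-yl]benzene-1,3-diol, (E) | CC(C)=CCC/C(C)=C/Cc1c(OCC=C)ccc2cc(-c3cc(O)cc(O)c3)oc12 | intermediate
20 | 5-(7-geranyl-6-hydroxybenzofuran-2-yl)benzene-1,3-diol, (E) | CC(C)=CCC/C(C)=C/Cc1c(O)ccc2cc(-c3cc(O)cc(O)c3)oc12 | target

## Step count and risks

Total step count: 10. Longest linear sequence: 10 steps, from 1 to 20.

**Step 8 (key step).** The chain may close the wrong way (Claisen condensation onto the ester, or lactonisation to a pyranone). Addition to the C7 ketone may also be slow because the electron-rich benzofuran lowers its electrophilicity, leaving time for hydrolytic cleavage of the polyketone. The fallback sets out from 12 and comes back to the route at 18, which gives 19 as in step 9. It locks the ester carbonyl in a ring so that only the aldol mode is open.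
- Commercial 2,2,6-trimethyl-4H-1,3-dioxin-4-one is C-acetylated through its lithium dienolate to 2,2-dimethyl-6-(2-oxopropyl)-4H-1,3-dioxin-4-one F1.
- The dilithium dianion of this reagent is acylated by 12 at its terminal carbon to 6-{4-[6-(allyloxy)-7-geranylbenzofuran-2-yl]-2,4-dioxobutyl}-2,2-dimethyl-4H-1,3-dioxin-4-one F2.
- Et3N in CH2Cl2 induces the known aldol cyclisation–dehydration of such diketo-dioxinones to 5-[6-(allyloxy)-7-geranylbenzofuran-2-yl]-7-hydroxy-2,2-dimethyl-4H-1,3-benzodioxin-4-one F3.
- Aqueous KOH opens the acetonide of this product to 18.

**Step 7.** Proton transfer from the acidic product to the trianion may stall the acylation. Acylation may also occur at oxygen or at an internal carbon, and any free amide base may isomerise the allyl ether. The fallback sets out from 12 and comes back at 18. It builds the chain in two stages: the dianion of pentane-2,4-dione is acylated by 12 to 1-[6-(allyloxy)-7-geranylbenzofuran-2-yl]hexane-1,3,5-trione F4. The trianion of this triketone (LiN(i-Pr)2, THF) is carboxylated with CO2 at its terminal carbon to 7-[6-(allyloxy)-7-geranylbenzofuran-2-yl]-3,5,7-trioxoheptanoic acid F5. A carboxylate cannot act as a Claisen acceptor, so in buffered water near pH 8 this acid should close by the aldol mode to 18.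

**Step 3.** Deprotonation may occur at the benzylic and allylic CH2 between the two acetal ethers instead of on the ring, which would lead to formylation of the chain or migration of the double bond. The fallback sets out from 5 and comes back at 8, with no organolithium touching the chain-bearing arene after step 2. Aqueous HCl in MeOH removes both acetals to give 2-geranylbenzene-1,3-diol F6. Magnesium-mediated ortho-formylation (MgCl2, Et3N, paraformaldehyde, MeCN, reflux) then delivers the formyl group ortho to a hydroxyl.

**Step 9.** Acyl–oxygen hydrolysis of the doubly ortho-substituted, phenoxide-deactivated ester may be sluggish. Long heating of the phenoxides invites oxidation and migration of the allyl double bond. The fallback sets out from 17 and comes back at 18. It cleaves the ester at the methyl carbon instead of the carbonyl carbon: LiSPr in DMF at rt to 50 °C demethylates by SN2 attack, and acidification to pH 5 with warming releases CO2 to give 19. This fallback makes no new compound (F0).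

## Further compounds

F1 | step 8 | 2,2-dimethyl-6-(2-oxopropyl)-4H-1,3-dioxin-4-one | CC(=O)CC1=CC(=O)OC(C)(C)O1
F2 | step 8 | 6-{4-[6-(allyloxy)-7-geranylbenzofuran-2-yl]-2,4-dioxobutyl}-2,2-dimethyl-4H-1,3-dioxin-4-one, (E) | CC(C)=CCC/C(C)=C/Cc1c(OCC=C)ccc2cc(C(=O)CC(=O)CC3=CC(=O)OC(C)(C)O3)oc12
F3 | step 8 | 5-[6-(allyloxy)-7-geranylbenzofuran-2-yl]-7-hydroxy-2,2-dimethyl-4H-1,3-benzodioxin-4-one, (E) | CC(C)=CCC/C(C)=C/Cc1c(OCC=C)ccc2cc(-c3cc(O)cc4OC(C)(C)OC(=O)c34)oc12
F4 | step 7 | 1-[6-(allyloxy)-7-geranylbenzofuran-2-yl]hexane-1,3,5-trione, (E) | CC(C)=CCC/C(C)=C/Cc1c(OCC=C)ccc2cc(C(=O)CC(=O)CC(C)=O)oc12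
F5 | step 7 | 7-[6-(allyloxy)-7-geranylbenzofuran-2-yl]-3,5,7-trioxoheptanoic acid, (E) | CC(C)=CCC/C(C)=C/Cc1c(OCC=C)ccc2cc(C(=O)CC(=O)CC(=O)CC(=O)O)oc12
F6 | step 3 | 2-geranylbenzene-1,3-diol, (E) | CC(C)=CCC/C(C)=C/Cc1c(O)cccc1O
F0 | step 9 | none | none
A1 | alternative 1 | 2-[3,5-bis(tert-butyldimethylsilyloxy)phenyl]-6-(tert-butyldimethylsilyloxy)-7-geranylbenzofuran, (E) | CC(C)=CCC/C(C)=C/Cc1c(O[Si](C)(C)C(C)(C)C)ccc2cc(-c3cc(O[Si](C)(C)C(C)(C)C)cc(O[Si](C)(C)C(C)(C)C)c3)oc12
A2 | alternative 1 | 2-formyl-6-geranyl-5-(tert-butyldimethylsilyloxy)phenyl 3,5-bis(tert-butyldimethylsilyloxy)benzoate, (E) | CC(C)=CCC/C(C)=C/Cc1c(O[Si](C)(C)C(C)(C)C)ccc(C=O)c1OC(=O)c1cc(O[Si](C)(C)C(C)(C)C)cc(O[Si](C)(C)C(C)(C)C)c1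
A3 | alternative 2 | 7-geranyl-4-(tert-butyldimethylsilyloxy)-2-[3,5-bis(triisopropylsilyloxy)phenyl]-4,5-dihydrobenzofuran-6(7H)-one, (E) chain, mixture of diastereomers | CC(C)=CCC/C(C)=C/CC1C(=O)CC(O[Si](C)(C)C(C)(C)C)c2cc(-c3cc(O[Si](C(C)C)(C(C)C)C(C)C)cc(O[Si](C(C)C)(C(C)C)C(C)C)c3)oc21
A4 | alternative 2 | (8E)-6-{5-[3,5-bis(triisopropylsilyloxy)phenyl]-1,3-oxazol-2-yl}-3-(tert-butyldimethylsilyloxy)-9,13-dimethyltetradeca-8,12-dien-1-yn-5-one, mixture of diastereomers | CC(C)=CCC/C(C)=C/CC(C(=O)CC(O[Si](C)(C)C(C)(C)C)C#C)c1ncc(-c2cc(O[Si](C(C)C)(C(C)C)C(C)C)cc(O[Si](C(C)C)(C(C)C)C(C)C)c2)o1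
A5 | alternative 3 | 7-geranyl-2-[3,5-bis(triisopropylsilyloxy)phenyl]benzofuran-6-ol, (E) | CC(C)=CCC/C(C)=C/Cc1c(O)ccc2cc(-c3cc(O[Si](C(C)C)(C(C)C)C(C)C)cc(O[Si](C(C)C)(C(C)C)C(C)C)c3)oc12
A6 | alternative 3 | 5-[3,5-bis(triisopropylsilyloxy)phenyl]-2-[(5E)-6,10-dimethyl-2-oxoundeca-5,9-dien-3-yl]furan-3-carbaldehyde, racemic | CC(C)=CCC/C(C)=C/CC(C(C)=O)c1oc(-c2cc(O[Si](C(C)C)(C(C)C)C(C)C)cc(O[Si](C(C)C)(C(C)C)C(C)C)c2)cc1C=O
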